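**Plan**

- Retrosynthesis: the two epoxides (C1–O–C2, C4–O–C5) are removed first. The C13 acetate is traced back by allylic transposition to a C7 carbinol, and the butenolide is opened at C7–C11 to a C6 O-acrylate on a C7 ketone. Then the O8 ester, the C1=C2 bond (ring-closing enyne metathesis, C14 from ethylene) and the C5–C6 bond (Nozaki–Hiyama–Kishi) are cut.
- Feature used: in the lactone O6–C12(=O)–C11(C13H2OAc)=C7, the carbons C11–C12–C13 are an acrylate in disguise, and C7 lies between the oxygenated carbons C6 and C8. A C6 O-acrylate on an α,α′-dioxygenated C7 ketone therefore closes the five-membered ring by a Morita–Baylis–Hillman aldol.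
- Forward order: 2-deoxy-D-ribose (C6–C10) → alkyne (adds C1) → C5–C6 coupling with a C2–C5 vinyl iodide → ten-membered ring → C6 acrylate, O8 ester, C7 ketone → butenolide → C13 acetate → epoxides.
- Stereochemistry: C8 is C3 of the sugar. C6 comes from Felkin–Anh addition next to sugar C4 (= C7, a relay centre that is later oxidised). C1/C2 come from Shi catalyst control on the Z-alkene. C4/C5 come from peripheral dioxirane attack on the E-alkene under A1,3 control from C6.

Key step: step 13

Remark: germacrane numbering is used throughout, also for acyclic precursors (ring C1–C10, C12 lactone carbonyl, C13 the CH2O carbon on C11, C14 the methylene on C10, C15 the methyl on C4); CIP descriptors at C6 and C7 change with the substituents although the spatial arrangement is kept; 1 is drawn open-chain; the Shi oxazolidinone ketone is assumed to be a purchasable catalyst.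

**Step 1**
Reactants: 1 2-deoxy-D-ribose
Product: 2 2-deoxy-3,4-O-isopropylidene-D-erythro-pentopyranose
Conditions: 2-methoxypropene, PPTS (cat.), EtOAc, 0 °C to rt
Reagents that add atoms: 2-methoxypropene COC(C)=C
Why: Kinetic ketal exchange on the cis-3,4-diol of the pyranose form leaves the lactol (latent C10 aldehyde) and the ring oxygen (future C6 hydroxyl) free, and no stereocentre is formed.

**Step 2**
Reactants: 2 2-deoxy-3,4-O-isopropylidene-D-erythro-pentopyranose
Product: 3 [(4R,5S)-2,2-dimethyl-5-(prop-2-yn-1-yl)-1,3-dioxolan-4-yl]methanol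
Conditions: Ohira–Bestmann reagent, K2CO3, MeOH, rt to 40 °C
Reagents that add atoms: dimethyl (1-diazo-2-oxopropyl)phosphonate COP(=O)(OC)C(=[N+]=[N-])C(C)=O
Why: Seyferth–Gilbert homologation acts on the open-chain aldehyde tautomer of the lactol, turns C10 into a terminal alkyne (the new carbon is C1) and releases the primary C6 hydroxyl, with C7 and C8 untouched.

**Step 3**
Reactants: 3 [(4R,5S)-2,2-dimethyl-5-(prop-2-yn-1-yl)-1,3-dioxolan-4-yl]methanol
Product: 4 (4S,5S)-2,2-dimethyl-5-(prop-2-yn-1-yl)-1,3-dioxolane-4-carbaldehyde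
Conditions: Dess–Martin periodinane, CH2Cl2, 0 °C to rt, used crude
Reagents that add atoms: none
Why: Dess–Martin oxidation under non-basic conditions should give the α-alkoxy aldehyde without epimerising the cis-dioxolane centre C7.

**Step 4**
Reactants: 5 pent-1-en-4-yne
Product: 6 (E)-1-iodo-2-methylpenta-1,4-diene
Conditions: Me3Al, Cp2ZrCl2 (0.25 equiv), CH2Cl2, 0 °C to rt; then I2, THF, −30 °C
Reagents that add atoms: trimethylaluminium C[Al](C)C; iodine II
Why: Negishi zirconium-catalysed carboalumination adds methyl and aluminium syn across the alkyne with aluminium on the terminal carbon, and iodinolysis with retention gives the E vinyl iodide (C2–C5 plus C15).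

**Step 5**
Reactants: 4 (4S,5S)-2,2-dimethyl-5-(prop-2-yn-1-yl)-1,3-dioxolane-4-carbaldehyde; 6 (E)-1-iodo-2-methylpenta-1,4-diene
Product: 7 (1R,2E)-1-[(4R,5S)-2,2-dimethyl-5-(prop-2-yn-1-yl)-1,3-dioxolan-4-yl]-3-methylhexa-2,5-dien-1-ol
Conditions: CrCl2 (5 equiv), NiCl2 (1 mol %), DMF, rt
Reagents that add atoms: none
Why: Nozaki–Hiyama–Kishi coupling (a non-basic vinylchromium reagent that tolerates the acidic alkyne C–H) forms C5–C6 with retention of the E geometry, and Felkin–Anh addition anti to the C7–O bond sets the 6,7-anti carbinol (6R here, 6S in the target).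

**Step 6**
Reactants: 7 (1R,2E)-1-[(4R,5S)-2,2-dimethyl-5-(prop-2-yn-1-yl)-1,3-dioxolan-4-yl]-3-methylhexa-2,5-dien-1-ol
Product: 9 (1Z,4E,6R,7R,8S)-7,8-O-isopropylidene-11,12,13-trinorgermacra-1,4,10(14)-triene-6,7,8-triol, via acyclic tetraene 8 (not isolated)
Conditions: second-generation Grubbs catalyst (10 mol %), ethylene (1 atm), CH2Cl2, 1 mM, rt; then argon purge, 40 °C
Reagents that add atoms: ethylene C=C
Why: Tandem ethylene cross-enyne metathesis and diene–ene ring-closing metathesis: the alkyne first becomes the 2-substituted butadiene 8 (C14 from ethylene), whose vinyl group then closes onto the allyl terminus, the cis-fused dioxolane holding C6 and C9 syn and the ten-membered ring with an E-alkene nearby favouring the Z-C1=C2 bond.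

**Step 7**
Reactants: 9 (1Z,4E,6R,7R,8S)-7,8-O-isopropylidene-11,12,13-trinorgermacra-1,4,10(14)-triene-6,7,8-triol
Product: 10 (1Z,4E,6R,7S,8S)-6-O-acryloyl-7,8-O-isopropylidene-11,12,13-trinorgermacra-1,4,10(14)-triene-6,7,8-triol
Conditions: acryloyl chloride, iPr2NEt, CH2Cl2, −20 to 0 °C
Reagents that add atoms: acryloyl chloride C=CC(=O)Cl
Why: O-Acylation of the only free hydroxyl installs C11–C13 of the future butenolide as an acrylate.

**Step 8**
Reactants: 10 (1Z,4E,6R,7S,8S)-6-O-acryloyl-7,8-O-isopropylidene-11,12,13-trinorgermacra-1,4,10(14)-triene-6,7,8-triol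
Product: 11 (1Z,4E,6R,7S,8S)-6-O-acryloyl-11,12,13-trinorgermacra-1,4,10(14)-triene-6,7,8-triol
Conditions: AcOH/H2O (4:1), 40 °C
Reagents that add atoms: none
Why: Acid hydrolysis of the cis-dioxolane, done before any epoxide is present, releases the C7/C8 diol while the acrylate and the diene should survive aqueous acetic acid.

**Step 9**
Reactants: 12 ethyl 2-(hydroxymethyl)prop-2-enoate
Product: 13 ethyl 2-{[(tert-butyldimethylsilyl)oxy]methyl}prop-2-enoate
Conditions: TBSCl, imidazole, CH2Cl2, 0 °C to rt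
Reagents that add atoms: tert-butyldimethylsilyl chloride CC(C)(C)[Si](C)(C)Cl
Why: Standard imidazole-promoted silylation of the primary allylic alcohol.

**Step 10**
Reactants: 13 ethyl 2-{[(tert-butyldimethylsilyl)oxy]methyl}prop-2-enoate
Product: 14 2-{[(tert-butyldimethylsilyl)oxy]methyl}prop-2-enoic acid
Conditions: LiOH·H2O, THF/H2O (3:1), 0 °C; then 1 M HCl to pH 4
Reagents that add atoms: lithium hydroxide [Li+].[OH-]
Why: Saponification of the ethyl ester, the primary TBS ether being stable to cold LiOH and brief mild acidification.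

**Step 11**
Reactants: 11 (1Z,4E,6R,7S,8S)-6-O-acryloyl-11,12,13-trinorgermacra-1,4,10(14)-triene-6,7,8-triol; 14 2-{[(tert-butyldimethylsilyl)oxy]methyl}prop-2-enoic acid
Product: 15 (1Z,4E,6R,7S,8S)-6-O-acryloyl-8-O-(2-{[(tert-butyldimethylsilyl)oxy]methyl}acryloyl)-11,12,13-trinorgermacra-1,4,10(14)-triene-6,7,8-triol
Conditions: DCC (1.1 equiv), DMAP (10 mol %), CH2Cl2, −20 °C
Reagents that add atoms: none
Why: Steglich esterification at low temperature is expected at the C8 hydroxyl, which has the C9 methylene as neighbour, in preference to the C7 hydroxyl, which sits between two branched oxygenated carbons and is deactivated by the C6 acyloxy group.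

**Step 12**
Reactants: 15 (1Z,4E,6R,7S,8S)-6-O-acryloyl-8-O-(2-{[(tert-butyldimethylsilyl)oxy]methyl}acryloyl)-11,12,13-trinorgermacra-1,4,10(14)-triene-6,7,8-triol
Product: 16 (1Z,4E,6R,8S)-6-acryloyloxy-8-(2-{[(tert-butyldimethylsilyl)oxy]methyl}acryloyloxy)-11,12,13-trinorgermacra-1,4,10(14)-trien-7-one
Conditions: Dess–Martin periodinane, CH2Cl2, 0 °C to rt
Reagents that add atoms: none
Why: Dess–Martin oxidation of the remaining secondary alcohol gives the α,α′-bis(acyloxy) ketone and erases the relay stereocentre C7 under non-basic conditions that should not epimerise C6 or C8.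

**Step 13**
Reactants: 16 (1Z,4E,6R,8S)-6-acryloyloxy-8-(2-{[(tert-butyldimethylsilyl)oxy]methyl}acryloyloxy)-11,12,13-trinorgermacra-1,4,10(14)-trien-7-one
Product: 17 (1Z,4E,6R,8S)-7-hydroxy-8-(2-{[(tert-butyldimethylsilyl)oxy]methyl}acryloyloxy)germacra-1,4,10(14),11(13)-tetraen-12,6-olide (C7 configuration not defined)
Conditions: quinuclidine (1.0 equiv), DME, 0 °C
Reagents that add atoms: none
Why: Intramolecular Morita–Baylis–Hillman reaction: quinuclidine adds to C13 of the C6 acrylate, the ammonium enolate attacks the C7 ketone through C11 (5-exo-trig aldol that closes the five-membered lactone O6–C12–C11–C7–C6 by the C7–C11 bond), and proton transfer with E1cB loss of the amine restores C11=C13. The closest known reactions are amine-promoted intramolecular Morita–Baylis–Hillman cyclisations of acrylamides onto tethered ketones (γ-lactams) and of acrylates of α-hydroxy aldehydes (α-methylene-β-hydroxy-γ-lactones). The only new stereocentre is the tertiary carbinol C7, set by the ketone face that the enolate tethered at C6 can reach, and its configuration does not matter because C7 becomes sp2 in step 14. The step needs chemoselectivity between two acrylic esters and no epimerisation at C6 or C8: the 2-substituted acrylate on O8 adds amines far more slowly and its adduct has no α-hydrogen to turn over, while the two α-acyloxy groups make the C7 ketone electrophilic enough to react at 0 °C with a weakly basic nucleophile.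

**Step 14**
Reactants: 17 (1Z,4E,6R,8S)-7-hydroxy-8-(2-{[(tert-butyldimethylsilyl)oxy]methyl}acryloyloxy)germacra-1,4,10(14),11(13)-tetraen-12,6-olide
Product: 19 (1Z,4E,6R,8S)-13-acetoxy-8-(2-{[(tert-butyldimethylsilyl)oxy]methyl}acryloyloxy)germacra-1,4,7(11),10(14)-tetraen-12,6-olide, via tertiary acetate 18 (not isolated)
Conditions: Ac2O (3 equiv), DMAP (2 equiv), CH2Cl2, rt to 35 °C
Reagents that add atoms: acetic anhydride CC(=O)OC(C)=O
Why: DMAP-catalysed acetylation of the tertiary allylic alcohol is followed in the same flask by DMAP-mediated SN2′/SN2 1,3-transposition of the Morita–Baylis–Hillman acetate, driven by the conjugated tetrasubstituted C7=C11 butenolide and the primary acetate at C13.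

**Step 15**
Reactants: 19 (1Z,4E,6R,8S)-13-acetoxy-8-(2-{[(tert-butyldimethylsilyl)oxy]methyl}acryloyloxy)germacra-1,4,7(11),10(14)-tetraen-12,6-olide
Product: 20 (1Z,4E,6R,8S)-13-acetoxy-8-[2-(hydroxymethyl)acryloyloxy]germacra-1,4,7(11),10(14)-tetraen-12,6-olide
Conditions: Et3N·3HF, THF, rt
Reagents that add atoms: none
Why: Fluoride cleavage of the primary silyl ether is done before the acid-sensitive epoxides are introduced, and the esters and the allylic acetate are not touched.

**Step 16**
Reactants: 20 (1Z,4E,6R,8S)-13-acetoxy-8-[2-(hydroxymethyl)acryloyloxy]germacra-1,4,7(11),10(14)-tetraen-12,6-olide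
Product: 21 (1R,2S,4E,6R,8S)-13-acetoxy-1,2-epoxy-8-[2-(hydroxymethyl)acryloyloxy]germacra-4,7(11),10(14)-trien-12,6-olide
Conditions: Shi N-aryl oxazolidinone ketone (30 mol %), Oxone, K2CO3, Bu4NHSO4 (cat.), DME–dimethoxymethane/aq. buffer pH 8, −10 to 0 °C
Reagents that add atoms: potassium peroxymonosulfate (active part of Oxone) [K+].[O-]S(=O)(=O)OO
Why: Shi asymmetric epoxidation with the ketone designed for conjugated cis-alkenes: the chiral dioxirane reacts stereospecifically (cis geometry kept) at the most electron-rich π-bond, the Z-C1=C2 alkene of the diene, with the C10=C14 π-substituent beside the oxazolidinone in the spiro transition state, so that the catalyst antipode which converts cis-β-methylstyrene into its (1R,2S)-oxide should set 1R,2S here, while C4=C5 is deactivated by the allylic lactone oxygen.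

**Step 17**
Reactants: 21 (1R,2S,4E,6R,8S)-13-acetoxy-1,2-epoxy-8-[2-(hydroxymethyl)acryloyloxy]germacra-4,7(11),10(14)-trien-12,6-olide
Product: 22 (1R,2S,4R,5R,6S,8S)-13-acetoxy-1,2:4,5-diepoxy-8-[2-(hydroxymethyl)acryloyloxy]germacra-7(11),10(14)-dien-12,6-olide (CNP0233746.1)
Conditions: dimethyldioxirane (acetone solution), CH2Cl2, −20 to 0 °C
Reagents that add atoms: dimethyldioxirane CC1(C)OO1
Why: Neutral dioxirane epoxidation of the remaining nucleophilic alkene: only the outer face of the E-C4=C5 bond of the ten-membered ring is open, and A1,3 strain with C15 keeps H6 in the alkene plane so that oxygen arrives anti to C7 to give the trans 4R,5R epoxide, while C10=C14 is now deactivated by the adjacent epoxide and the two acrylic alkenes are electron-poor.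

**Compound list**

1 | 2-deoxy-D-ribose, (3S,4R)-3,4,5-trihydroxypentanal | O=CC[C@H](O)[C@H](O)CO | starting material
2 | 2-deoxy-3,4-O-isopropylidene-D-erythro-pentopyranose (anomeric mixture) | OC1C[C@@H]2OC(C)(C)O[C@@H]2CO1 | intermediate
3 | [(4R,5S)-2,2-dimethyl-5-(prop-2-yn-1-yl)-1,3-dioxolan-4-yl]methanol | C#CC[C@@H]1OC(C)(C)O[C@@H]1CO | intermediate
4 | (4S,5S)-2,2-dimethyl-5-(prop-2-yn-1-yl)-1,3-dioxolane-4-carbaldehyde | C#CC[C@@H]1OC(C)(C)O[C@@H]1C=O | intermediate
5 | pent-1-en-4-yne | C=CCC#C | starting material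
6 | (E)-1-iodo-2-methylpenta-1,4-diene | C=CC/C(C)=C/I | intermediate
7 | (1R,2E)-1-[(4R,5S)-2,2-dimethyl-5-(prop-2-yn-1-yl)-1,3-dioxolan-4-yl]-3-methylhexa-2,5-dien-1-ol | C#CC[C@@H]1OC(C)(C)O[C@@H]1[C@H](O)/C=C(C)/CC=C | intermediate
8 | (1R,2E)-1-[(4R,5S)-2,2-dimethyl-5-(2-methylidenebut-3-en-1-yl)-1,3-dioxolan-4-yl]-3-methylhexa-2,5-dien-1-ol | C=CC(=C)C[C@@H]1OC(C)(C)O[C@@H]1[C@H](O)/C=C(C)/CC=C | intermediate (not isolated)
9 | (1Z,4E,6R,7R,8S)-7,8-O-isopropylidene-11,12,13-trinorgermacra-1,4,10(14)-triene-6,7,8-triol | CC1(C)O[C@H]2CC(=C)/C=C\C/C(C)=C/[C@@H](O)[C@H]2O1 | intermediate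
10 | (1Z,4E,6R,7S,8S)-6-O-acryloyl-7,8-O-isopropylidene-11,12,13-trinorgermacra-1,4,10(14)-triene-6,7,8-triol | CC1(C)O[C@H]2CC(=C)/C=C\C/C(C)=C/[C@@H](OC(=O)C=C)[C@H]2O1 | intermediate
11 | (1Z,4E,6R,7S,8S)-6-O-acryloyl-11,12,13-trinorgermacra-1,4,10(14)-triene-6,7,8-triol | O[C@H]1CC(=C)/C=C\C/C(C)=C/[C@@H](OC(=O)C=C)[C@H]1O | intermediate
12 | ethyl 2-(hydroxymethyl)prop-2-enoate | C=C(CO)C(=O)OCC | starting material
13 | ethyl 2-{[(tert-butyldimethylsilyl)oxy]methyl}prop-2-enoate | C=C(CO[Si](C)(C)C(C)(C)C)C(=O)OCC | intermediate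
14 | 2-{[(tert-butyldimethylsilyl)oxy]methyl}prop-2-enoic acid | C=C(CO[Si](C)(C)C(C)(C)C)C(=O)O | intermediate
15 | (1Z,4E,6R,7S,8S)-6-O-acryloyl-8-O-(2-{[(tert-butyldimethylsilyl)oxy]methyl}acryloyl)-11,12,13-trinorgermacra-1,4,10(14)-triene-6,7,8-triol | C=C(CO[Si](C)(C)C(C)(C)C)C(=O)O[C@H]1CC(=C)/C=C\C/C(C)=C/[C@@H](OC(=O)C=C)[C@H]1O | intermediate
16 | (1Z,4E,6R,8S)-6-acryloyloxy-8-(2-{[(tert-butyldimethylsilyl)oxy]methyl}acryloyloxy)-11,12,13-trinorgermacra-1,4,10(14)-trien-7-one | C=C(CO[Si](C)(C)C(C)(C)C)C(=O)O[C@H]1CC(=C)/C=C\C/C(C)=C/[C@@H](OC(=O)C=C)C1=O | intermediate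
17 | (1Z,4E,6R,8S)-7-hydroxy-8-(2-{[(tert-butyldimethylsilyl)oxy]methyl}acryloyloxy)germacra-1,4,10(14),11(13)-tetraen-12,6-olide (C7 not defined) | C=C(CO[Si](C)(C)C(C)(C)C)C(=O)O[C@H]1CC(=C)/C=C\C/C(C)=C/[C@H]2OC(=O)C(=C)C12O | intermediate
18 | (1Z,4E,6R,8S)-7-acetoxy-8-(2-{[(tert-butyldimethylsilyl)oxy]methyl}acryloyloxy)germacra-1,4,10(14),11(13)-tetraen-12,6-olide (C7 not defined) | C=C(CO[Si](C)(C)C(C)(C)C)C(=O)O[C@H]1CC(=C)/C=C\C/C(C)=C/[C@H]2OC(=O)C(=C)C12OC(C)=O | intermediate (not isolated)
19 | (1Z,4E,6R,8S)-13-acetoxy-8-(2-{[(tert-butyldimethylsilyl)oxy]methyl}acryloyloxy)germacra-1,4,7(11),10(14)-tetraen-12,6-olide | C=C(CO[Si](C)(C)C(C)(C)C)C(=O)O[C@H]1CC(=C)/C=C\C/C(C)=C/[C@H]2OC(=O)C(COC(C)=O)=C12 | intermediate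
20 | (1Z,4E,6R,8S)-13-acetoxy-8-[2-(hydroxymethyl)acryloyloxy]germacra-1,4,7(11),10(14)-tetraen-12,6-olide | C=C(CO)C(=O)O[C@H]1CC(=C)/C=C\C/C(C)=C/[C@H]2OC(=O)C(COC(C)=O)=C12 | intermediate
21 | (1R,2S,4E,6R,8S)-13-acetoxy-1,2-epoxy-8-[2-(hydroxymethyl)acryloyloxy]germacra-4,7(11),10(14)-trien-12,6-olide | C=C(CO)C(=O)O[C@H]1CC(=C)[C@H]2O[C@H]2C/C(C)=C/[C@H]2OC(=O)C(COC(C)=O)=C12 | intermediate
22 | (1R,2S,4R,5R,6S,8S)-13-acetoxy-1,2:4,5-diepoxy-8-[2-(hydroxymethyl)acryloyloxy]germacra-7(11),10(14)-dien-12,6-olide (CNP0233746.1) | C=C(CO)C(=O)O[C@H]1CC(=C)[C@H]2O[C@H]2C[C@@]2(C)O[C@@H]2[C@H]2OC(=O)C(COC(C)=O)=C12 | target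

**Totals**

Total step count: 17. Longest linear sequence: 14 steps (steps 1–3, 5–8 and 11–17, from 2-deoxy-D-ribose).

**Steps most likely to fail**

1. Step 6 (ring closure). The alkyne may oligomerise, the ring may close in the exo mode on the 1,1-disubstituted alkene to a nine-membered vinylcycloalkene, or Z-selectivity may be lost. The fallback sets out from 3 and comes back at 9. The diene is installed before the chain is joined, so the ring is closed by plain olefin–olefin metathesis with no alkyne in the flask. Ethylene cross-enyne metathesis of 3 (second-generation Grubbs catalyst, ethylene 1 atm, CH2Cl2, rt) should give [(4R,5S)-2,2-dimethyl-5-(2-methylidenebut-3-en-1-yl)-1,3-dioxolan-4-yl]methanol F1. Dess–Martin oxidation gives (4S,5S)-2,2-dimethyl-5-(2-methylidenebut-3-en-1-yl)-1,3-dioxolane-4-carbaldehyde F2. Nozaki–Hiyama–Kishi coupling with 6 under the conditions of step 5 gives 8, now isolated. Diene–ene ring-closing metathesis of 8 (second-generation Hoveyda–Grubbs catalyst, toluene, 1 mM, 60 °C, argon sparge, no ethylene) leads to 9.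

2. Step 13 (key lactone closure). Addition to the hindered ring ketone may be slow, so that amine-induced epimerisation at C6 or C8, acyl migration or retro-aldol compete. The fallback sets out from 16 and comes back at 17, and replaces the catalytic process by a stoichiometric Michael–aldol/elimination sequence. Me2AlSPh (from Me3Al and PhSH, CH2Cl2, −78 °C) adds thiolate to C13, and the aluminium enolate closes the lactone on C7 (tandem thia-Michael–aldol). This gives (1Z,4E,6R,8S)-7-hydroxy-13-(phenylsulfanyl)-8-(2-{[(tert-butyldimethylsilyl)oxy]methyl}acryloyloxy)germacra-1,4,10(14)-trien-12,6-olide F3. mCPBA (1.0 equiv, −78 °C) oxidises sulfur selectively to the 13-(phenylsulfinyl) analogue F4. Thermal syn-elimination (toluene, 90 °C, CaCO3) restores C11=C13 and gives 17.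

3. Step 16 (vinyl epoxide). Site selectivity may be insufficient (attack at C10=C14 or C4=C5), or facial selectivity on the macrocyclic Z-alkene may be poor. The fallback sets out from 20 and comes back at 21, and changes the oxidant class from a dioxirane to a metal-oxo species. Jacobsen–Katsuki epoxidation uses [N,N′-bis(3,5-di-tert-butylsalicylidene)cyclohexane-1,2-diamine]MnCl (trivalent manganese), NaOCl, 4-phenylpyridine N-oxide, CH2Cl2, 0 °C, with the ligand antipode chosen for the 1R,2S sense. Its stepwise radical-type addition favours the conjugated cis-alkene on electronic grounds, and the ring prevents the bond rotation that would erode the cis geometry. No new compound is made (F0).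

**Further compounds**

F1 | step 6 | [(4R,5S)-2,2-dimethyl-5-(2-methylidenebut-3-en-1-yl)-1,3-dioxolan-4-yl]methanol | C=CC(=C)C[C@@H]1OC(C)(C)O[C@@H]1CO
F2 | step 6 | (4S,5S)-2,2-dimethyl-5-(2-methylidenebut-3-en-1-yl)-1,3-dioxolane-4-carbaldehyde | C=CC(=C)C[C@@H]1OC(C)(C)O[C@@H]1C=O
F3 | step 13 | (1Z,4E,6R,8S)-7-hydroxy-13-(phenylsulfanyl)-8-(2-{[(tert-butyldimethylsilyl)oxy]methyl}acryloyloxy)germacra-1,4,10(14)-trien-12,6-olide (C7 and C11 not defined) | C=C(CO[Si](C)(C)C(C)(C)C)C(=O)O[C@H]1CC(=C)/C=C\C/C(C)=C/[C@H]2OC(=O)C(CSc3ccccc3)C12O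
F4 | step 13 | (1Z,4E,6R,8S)-7-hydroxy-13-(phenylsulfinyl)-8-(2-{[(tert-butyldimethylsilyl)oxy]methyl}acryloyloxy)germacra-1,4,10(14)-trien-12,6-olide (C7, C11 and sulfur not defined) | C=C(CO[Si](C)(C)C(C)(C)C)C(=O)O[C@H]1CC(=C)/C=C\C/C(C)=C/[C@H]2OC(=O)C(CS(=O)c3ccccc3)C12O
F0 | step 16 | none | none
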